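A direct plan would build the benzene ring onto a pyrrole: the Van Leusen product 3-acetyl-4-vinylpyrrole A1 would be formylated, N-tosylated and olefinated to the dibromovinyl triene A2.
Thermal 6π-electrocyclisation of A2 with loss of HBr would give 3-acetyl-6-bromo-1-tosylindole A3, and SeO2 oxidation with detosylation to the glyoxylic acid A4, coupling with a protected polyamine and acidolysis would follow.
Its weakest steps would be:
(a) the electrocyclisation with HBr loss: a gem-dibromo terminus has no precedent, the pyrrole sextet is broken, and 180 °C is needed on a polymerisable vinylpyrrole after five steps;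
(b) the Vilsmeier formylation: the choice between two open α-positions and the nucleophilic vinyl group would be left to chance, although the ring closure depends on it;
(c) the run-up as a whole: six steps only rebuild a bromobenzene ring that can be bought, and a late SeO2 oxidation is still needed to reach the glyoxyl level.

Plan of the new route: the retrosynthesis cuts the CH2–N bond at the secondary amine (SN2 with butane-1,4-diamine), then the amide C–N bond (ester aminolysis), then C3–C3a and N1–C2 of the pyrrole ring.
The enabling feature is that N1–C2=C3–C(=O) of the 3-acylindole is a vinylogous amide: the pyrrole ring is a cyclised N-aryl enaminone of ethyl pyruvate with C3 as its nucleophilic α-carbon.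
Br at C6 lies para to C3a, which maps onto the C–I carbon of commercial 5-bromo-2-iodoaniline.
The benzene ring is therefore bought with its bromine, and the pyrrole ring is closed second, by palladium catalysis, with the 1,2-dicarbonyl already in place.
Hence no benzannulation, no formylation of an open ring position, no oxidation to the glyoxyl level and no protecting group occur.

Key step: step 3

Remark: the free base drawn is taken as the target, so the last work-up is basic.

Step 1
Reactants: 1 ethyl pyruvate; 2 N,N-dimethylformamide dimethyl acetal
Product: 3 ethyl (E)-4-(dimethylamino)-2-oxobut-3-enoate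
Conditions: 2 (1.05 equiv), CH2Cl2, 0 °C → rt; concentrate, use crude
Reagents that add atoms: none
Why: Enaminone formation by condensation of a methyl ketone with a formamide acetal should take place at the only enolisable position of 1, the methyl group acidified by the 1,2-dicarbonyl, with loss of two molecules of MeOH, and the push–pull alkene should settle in the E form.

Step 2
Reactants: 3 ethyl (E)-4-(dimethylamino)-2-oxobut-3-enoate; 4 5-bromo-2-iodoaniline
Product: 5 ethyl (Z)-4-[(5-bromo-2-iodophenyl)amino]-2-oxobut-3-enoate
Conditions: AcOH, rt → 50 °C; dilute with water, filter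
Reagents that add atoms: none
Why: Amine exchange on a vinylogous amide (addition–elimination at the β-carbon) should be driven in AcOH because the expelled Me2NH is held as its acetate while the weakly basic aniline stays free, the product is fixed in the Z form by an N–H···O=C hydrogen bond, and neither the ketone nor the ester is attacked by so weak a nucleophile.

Step 3
Reactants: 5 ethyl (Z)-4-[(5-bromo-2-iodophenyl)amino]-2-oxobut-3-enoate
Product: 7 ethyl 2-(6-bromo-1H-indol-3-yl)-2-oxoacetate, via 3H-indole tautomer 6 (not isolated)
Conditions: Pd(OAc)2 (5 mol %), PPh3 (10 mol %), Et3N (2.5 equiv), degassed DMF, 80 °C, argon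
Reagents that add atoms: none
Why: Zerovalent palladium formed in the flask should insert into the C–I bond of 5, the nucleophilic α-carbon of the enaminone (the future C3) should then bind the divalent arylpalladium centre while Et3N takes up the proton, and C–C reductive elimination from the resulting six-membered azapalladacycle should form the C3–C3a bond and return the catalyst. The closest known reaction type is the palladium-catalysed cyclisation of N-(2-halophenyl) enaminones and enamino esters to 3-acylindoles and indole-3-carboxylates, an intramolecular Heck-type arylation of an enamine. The one ring closed is the five-membered pyrrole ring, formally in a 5-endo-trig mode with respect to the C2=C3 double bond but in fact through the six-membered palladacycle, and the first-formed 3H-indole 6 should tautomerise at once to the aromatic 1H-indole 7. No stereocentre remains, since C3 of 6 becomes sp2 and the Z/E geometry of 5 is lost. The step needs site selectivity between the two halogens, which the weaker C–I bond, the moderate temperature and a triarylphosphine ligand that activates aryl bromides only slowly should secure. The ring-fusion regiochemistry is fixed by the substrate, because iodine sits ortho to nitrogen and para to bromine, so that only the 6-bromo isomer can form.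

Step 4
Reactants: 7 ethyl 2-(6-bromo-1H-indol-3-yl)-2-oxoacetate; 8 3-chloropropan-1-amine hydrochloride
Product: 9 2-(6-bromo-1H-indol-3-yl)-N-(3-chloropropyl)-2-oxoacetamide
Conditions: 8 (3 equiv), Et3N (3 equiv), EtOH, rt → 50 °C
Reagents that add atoms: none
Why: Aminolysis of an α-keto ester by a primary amine should occur at the ester carbonyl, which the neighbouring ketone activates, whereas that ketone is a vinylogous amide through N1 and does not form an imine, the aryl bromide is inert, and the alkyl chloride is displaced much more slowly than the ester is opened at 50 °C.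

Step 5
Reactants: 9 2-(6-bromo-1H-indol-3-yl)-N-(3-chloropropyl)-2-oxoacetamide; 10 butane-1,4-diamine
Product: 12 didemnidine B, via iodopropyl amide 11 (not isolated)
Conditions: 10 (15 equiv), NaI (0.2 equiv), EtOH, 50 °C; excess 10 removed in vacuo; cold 1 M aq NaOH, extraction (CH2Cl2/i-PrOH)
Reagents that add atoms: none
Why: SN2 alkylation of an amine with Finkelstein assistance should give the monoalkylated diamine because the symmetrical diamine 10 is present in large excess and its two ends are equivalent, while the indole N–H and the amide N–H are not deprotonated by an alkylamine and the aryl bromide does not react without a metal catalyst, so that no protecting group is needed.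

Compound list
1 | ethyl pyruvate (ethyl 2-oxopropanoate) | CCOC(=O)C(C)=O | starting material
2 | N,N-dimethylformamide dimethyl acetal (1,1-dimethoxy-N,N-dimethylmethanamine) | COC(OC)N(C)C | starting material
3 | ethyl (E)-4-(dimethylamino)-2-oxobut-3-enoate | CCOC(=O)C(=O)/C=C/N(C)C | intermediate
4 | 5-bromo-2-iodoaniline | Nc1cc(Br)ccc1I | starting material
5 | ethyl (Z)-4-[(5-bromo-2-iodophenyl)amino]-2-oxobut-3-enoate | CCOC(=O)C(=O)/C=C\Nc1cc(Br)ccc1I | intermediate
6 | ethyl 2-(6-bromo-3H-indol-3-yl)-2-oxoacetate (racemic transient tautomer) | CCOC(=O)C(=O)C1C=Nc2cc(Br)ccc12 | intermediate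
7 | ethyl 2-(6-bromo-1H-indol-3-yl)-2-oxoacetate | CCOC(=O)C(=O)c1c[nH]c2cc(Br)ccc12 | intermediate
8 | 3-chloropropan-1-amine hydrochloride | NCCCCl.Cl | starting material
9 | 2-(6-bromo-1H-indol-3-yl)-N-(3-chloropropyl)-2-oxoacetamide | O=C(NCCCCl)C(=O)c1c[nH]c2cc(Br)ccc12 | intermediate
10 | butane-1,4-diamine (putrescine) | NCCCCN | starting material
11 | 2-(6-bromo-1H-indol-3-yl)-N-(3-iodopropyl)-2-oxoacetamide | O=C(NCCCI)C(=O)c1c[nH]c2cc(Br)ccc12 | intermediate
12 | didemnidine B | NCCCCNCCCNC(=O)C(=O)c1c[nH]c2cc(Br)ccc12 | target

Total steps: 5. Longest linear sequence: 5 steps (1 → 3 → 5 → 7 → 9 → 12).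

Steps most likely to fail

Step 3 (ring closure). Oxidative addition at the C–Br bond of 5 or of 7 could compete and lead to oligomers, the C–I bond could be reduced instead of coupled, or chelation of the catalyst by the 1,2-dicarbonyl could stall turnover. The fallback sets out from 4, closes the pyrrole ring through N1–C2 instead of C3–C3a, and comes back at 7. Sonogashira coupling of 4 with ethynyltrimethylsilane at the C–I bond, with PdCl2(PPh3)2, CuI and Et3N at rt, would give 5-bromo-2-[(trimethylsilyl)ethynyl]aniline F1. KOtBu in NMP at rt would then bring about 5-endo-dig hydroamination with loss of the silyl group and give 6-bromo-1H-indole F2. Oxalyl chloride in Et2O at 0 °C would acylate C3 to 2-(6-bromo-1H-indol-3-yl)-2-oxoacetyl chloride F3, which EtOH and Et3N would convert in the same flask into ester 7.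

Step 5 (amination). Intramolecular O-alkylation of the amide to a dihydro-1,3-oxazine, double alkylation of the diamine, or acyl transfer from the α-keto amide to the large excess of diamine could outrun the wanted substitution. The fallback sets out from 7, brings in the polyamine whole, and comes back at 12. Conjugate addition of commercial tert-butyl N-(4-aminobutyl)carbamate F4 to acrylonitrile in MeOH at rt would give tert-butyl N-[4-(2-cyanoethylamino)butyl]carbamate F5. Hydrogenation over Raney Ni in NH3/MeOH would give tert-butyl N-[4-(3-aminopropylamino)butyl]carbamate F6. Aminolysis of ester 7 by the primary amine of this triamine in EtOH at 50 °C, where the hindered secondary amine opens esters far more slowly, would give tert-butyl N-[4-[3-[[2-(6-bromo-1H-indol-3-yl)-2-oxoacetyl]amino]propylamino]butyl]carbamate F7. TFA in CH2Cl2 would give didemnidine B bis(trifluoroacetate) F8, from which cold aqueous NaOH would release 12.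

Step 4 (aminolysis). Free 3-chloropropan-1-amine could consume itself by self-alkylation faster than it opens the ester, whose reactivity is lowered by the vinylogous-amide ketone. The fallback sets out from 7, installs the leaving group after the amide bond, and comes back at 12. Heating 7 with 3-aminopropan-1-ol, a stable amine, in EtOH at 70 °C would give 2-(6-bromo-1H-indol-3-yl)-N-(3-hydroxypropyl)-2-oxoacetamide F9. MsCl and Et3N in THF at 0 °C would sulfonylate the primary alcohol before the indole N–H and give 3-[[2-(6-bromo-1H-indol-3-yl)-2-oxoacetyl]amino]propyl methanesulfonate F10. Excess 10 at rt, followed by aqueous NaOH work-up, would then give 12 directly.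

Further compounds
F1 | step 3 | 5-bromo-2-[(trimethylsilyl)ethynyl]aniline | C[Si](C)(C)C#Cc1ccc(Br)cc1N
F2 | step 3 | 6-bromo-1H-indole | Brc1ccc2cc[nH]c2c1
F3 | step 3 | 2-(6-bromo-1H-indol-3-yl)-2-oxoacetyl chloride | O=C(Cl)C(=O)c1c[nH]c2cc(Br)ccc12
F4 | step 5 | tert-butyl N-(4-aminobutyl)carbamate | CC(C)(C)OC(=O)NCCCCN
F5 | step 5 | tert-butyl N-[4-(2-cyanoethylamino)butyl]carbamate | CC(C)(C)OC(=O)NCCCCNCCC#N
F6 | step 5 | tert-butyl N-[4-(3-aminopropylamino)butyl]carbamate | CC(C)(C)OC(=O)NCCCCNCCCN
F7 | step 5 | tert-butyl N-[4-[3-[[2-(6-bromo-1H-indol-3-yl)-2-oxoacetyl]amino]propylamino]butyl]carbamate | CC(C)(C)OC(=O)NCCCCNCCCNC(=O)C(=O)c1c[nH]c2cc(Br)ccc12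
F8 | step 5 | didemnidine B bis(trifluoroacetate) | NCCCCNCCCNC(=O)C(=O)c1c[nH]c2cc(Br)ccc12.OC(=O)C(F)(F)F.OC(=O)C(F)(F)F
F9 | step 4 | 2-(6-bromo-1H-indol-3-yl)-N-(3-hydroxypropyl)-2-oxoacetamide | OCCCNC(=O)C(=O)c1c[nH]c2cc(Br)ccc12
F10 | step 4 | 3-[[2-(6-bromo-1H-indol-3-yl)-2-oxoacetyl]amino]propyl methanesulfonate | CS(=O)(=O)OCCCNC(=O)C(=O)c1c[nH]c2cc(Br)ccc12
A1 | direct plan | 3-acetyl-4-vinylpyrrole (1-(4-vinyl-1H-pyrrol-3-yl)ethanone) | CC(=O)c1c[nH]cc1C=C
A2 | direct plan | 1-[5-(2,2-dibromovinyl)-1-tosyl-4-vinylpyrrol-3-yl]ethanone | CC(=O)c1cn(S(=O)(=O)c2ccc(C)cc2)c(C=C(Br)Br)c1C=C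
A3 | direct plan | 3-acetyl-6-bromo-1-tosylindole (1-(6-bromo-1-tosylindol-3-yl)ethanone) | CC(=O)c1cn(S(=O)(=O)c3ccc(C)cc3)c2cc(Br)ccc12
A4 | direct plan | 2-(6-bromo-1H-indol-3-yl)-2-oxoacetic acid | OC(=O)C(=O)c1c[nH]c2cc(Br)ccc12
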